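The numbers in the tables were generated by integration for an exercise, noise included.

The pitfall I watched for was a ratio that looks flat while its earliest points are small amounts read with scatter.

| flask | solid substrate | remark | time |
|---|---|---|---|
| alder | 0.70 M | run made earlier |  |
| elm | 1.1 M | run made earlier |  |
| flask | 0.50 M |  | 8.0 h |

| run | time / h | target / % | isomer of the product / % |
|---|---|---|---|
| alder | 0.417 | 2.3 | 1.0 |
| alder | 0.667 | 4.5 | 2.1 |
| alder | 1.33 | 12.2 | 5.6 |
| alder | 2.50 | 27.6 | 13.1 |
| alder | 5.00 | 56.3 | 27.3 |
| elm | 0.417 | 1.0 | 0.4 |
| elm | 0.667 | 2.8 | 1.3 |
| elm | 1.33 | 7.9 | 4.1 |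
| elm | 2.50 | 17.2 | 7.2 |
| elm | 5.00 | 37.1 | 18.2 |

(each reading ± 0.5 percentage points)

- solid substrate is a solid; its amount is given per volume of the solution
- the earlier runs were read with a standard deviation of 0.5 percentage points
- at the start none of the solid substrate is in solution

1. share of target in target plus isomer of the product at 20 min
2. share of target in target plus isomer of the product at 80 min
3. share of target in target plus isomer of the product at 8.0 h

1. I folded the readings into a single number, the split (selectivity factor): target over isomer of the product at 5.00 h, both runs pooled, which came to 2.05.

2. In words, each part of isomer of the product stood beside that many parts of target, so the split gave a share of 67.2%. I committed to this for the flask at 80 min and 8.0 h.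

3. I then tested whether one number was enough. A slip of 0.5 percentage points on the isomer of the product at 1.33 h in the alder run moved the share from 66.7% to 70.5%. At 0.417 h in that run the same slip gave 60.5% to 82.1%, and 20 min comes earlier still. So for 20 min I held that whole window open.

4. The forecast gave 68.5% (64% to 73%), 68% (65.5% to 70.5%) and 67.5% (63% to 72%): “Target's share of the two products is flat within scatter”. Its range at 20 min was narrower than my window.

5. The flask gave 78.2%, 70.1% and 67.5%.

    solid substrate ⇌ starting material, rate k1*(cs1 - [starting material]) while solid is left; crystals form when [starting material] > cs1 (solubility = 0.460 M, k = 0.00607 min⁻¹)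
    starting material ⇌ other conformer (K = 1.10, k = 0.123 min⁻¹)
    other conformer ⇌ third conformer (K = 2.36, k = 0.00879 min⁻¹)
    other conformer → isomer of the product (k = 0.0242 min⁻¹)
    starting material → target (k = 0.0429 min⁻¹)
    third conformer → third product (k = 0.0631 min⁻¹)
    starting material ⇌ dormant form (K = 3.00, k = 0.00359 min⁻¹)

With the loss of other conformer to isomer of the product struck out, the share at 80 min reads 100%. The split's share of 67.2% lay 0.3 points from the flask at 8.0 h but 11 points from it at 20 min. The neighbour flask with 1.2 M of solid substrate gave 78.2% at 20 min, 11 points from that share, and 67.7% at 8.0 h, 0.5 points from it.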